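**Retrosynthetic overview**
1. Feature: ring A of the chroman (O1, C2, C3, C4, C4a, C5 to C8, C8a) has oxygen on four neighbouring carbons: OMe on C6, free OH on C7, OMe on C8 and O1 on C8a. C6-C7-C8 with its three oxygens is the skeleton of 1,3-dimethoxyacetone, and C5-C4a-C8a is an α-formyl ester unit.
2. The ring B quinone comes from its bis(benzyl) hydroquinone ether. Ring C is cut at O1-C2 (C8a phenol plus C2 primary alcohol, Mitsunobu).
3. Ring A is cut at C5-C6 and C8-C8a: a [3+3] addition-elimination/Claisen annulation of 1,3-dimethoxyacetone with the (3E,5S)-aminomethylene δ-lactone 16, whose ring oxygen becomes the C2 hydroxyl.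
4. 16 comes from δ-lactone 15, and 15 from the auxiliary-controlled Michael addition of ring B arylacetyl oxazolidinone 10 to tert-butyl acrylate (sets C3). 10 comes from 2,3-dimethoxyphenol.
5. Order of rings: ring B is present from the start, a temporary δ-lactone follows, then ring A, then ring C, and ring B is oxidised last.

Key step: step 12

Remark: all intermediates use the chroman numbering of the target; C3 reads as S from the SMILES string and stays S from 13 to 22 because the priority order CH2O or C(=O)N > aryl > CH2 > H never changes; the zinc reagent of step 5 is taken as the commercial ether solution.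

Step 1
Reactants: 1 2,3-dimethoxyphenol
Product: 2 2,3-dimethoxy-1,4-benzoquinone
Conditions: O2 (1 atm), Co(salen) (10 mol %), DMF, rt
Reagents that add atoms: dioxygen, O=O
Why: Cobalt-salen catalysed aerobic phenol oxidation puts oxygen on the free para position, the only site that leads to a para-quinone, and the two methoxy groups make the phenol electron-rich enough to react at room temperature.

Step 2
Reactants: 2 2,3-dimethoxy-1,4-benzoquinone
Product: 3 2,3-dimethoxybenzene-1,4-diol
Conditions: Na2S2O4, THF-H2O, rt, argon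
Reagents that add atoms: none
Why: Dithionite reduction of a para-quinone to its hydroquinone is fast at room temperature and leaves both methoxy groups untouched.

Step 3
Reactants: 3 2,3-dimethoxybenzene-1,4-diol
Product: 4 1,4-bis(benzyloxy)-2,3-dimethoxybenzene
Conditions: BnBr (2.4 equiv), K2CO3, DMF, 50 °C, argon
Reagents that add atoms: benzyl bromide, BrCc1ccccc1
Why: Double Williamson etherification of the two equivalent phenoxides installs ethers that withstand strong base and hydride and leave by hydrogenolysis at the end.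

Step 4
Reactants: 4 1,4-bis(benzyloxy)-2,3-dimethoxybenzene
Product: 5 1,4-bis(benzyloxy)-5-bromo-2,3-dimethoxybenzene
Conditions: NBS (1.0 equiv), MeCN, 0 °C, dark
Reagents that add atoms: N-bromosuccinimide, O=C1CCC(=O)N1Br
Why: Electrophilic aromatic bromination in a polar solvent takes one of the two symmetry-equivalent free ring positions, and one equivalent of reagent in the dark should stop at the monobromide without benzylic bromination.

Step 5
Reactants: 5 1,4-bis(benzyloxy)-5-bromo-2,3-dimethoxybenzene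
Product: 6 tert-butyl [2,5-bis(benzyloxy)-3,4-dimethoxyphenyl]acetate
Conditions: ClZnCH2CO2tBu (1.5 equiv), Pd2(dba)3 (2.5 mol %), XPhos (10 mol %), THF, 60 °C
Reagents that add atoms: 2-tert-butoxy-2-oxoethylzinc chloride, CC(C)(C)OC(=O)C[Zn]Cl
Why: Negishi-type coupling of a Reformatsky zinc enolate with an aryl bromide forms the aryl-CH2 bond without strong base, and the bulky biaryl phosphine copes with the electron-rich ortho-alkoxy bromide.

Step 6
Reactants: 6 tert-butyl [2,5-bis(benzyloxy)-3,4-dimethoxyphenyl]acetate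
Product: 7 [2,5-bis(benzyloxy)-3,4-dimethoxyphenyl]acetic acid
Conditions: TFA, CH2Cl2, 0 °C to rt
Reagents that add atoms: none
Why: Acidolysis of the tert-butyl ester through the tert-butyl cation frees the acid, while aryl benzyl and methyl ethers survive short exposure to dilute TFA.

Step 7
Reactants: 7 [2,5-bis(benzyloxy)-3,4-dimethoxyphenyl]acetic acid; 8 (4S)-4-benzyl-1,3-oxazolidin-2-one
Product: 10 (4S)-4-benzyl-3-{[2,5-bis(benzyloxy)-3,4-dimethoxyphenyl]acetyl}-1,3-oxazolidin-2-one, via mixed pivalic anhydride 9 (not isolated)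
Conditions: PivCl, Et3N, THF, -20 °C; then LiCl, 8, -20 °C to rt
Reagents that add atoms: pivaloyl chloride, CC(C)(C)C(=O)Cl (its acyl group stands in 9 only)
Why: In this mixed-anhydride N-acylation the LiCl-activated oxazolidinone attacks the less hindered arylacetyl carbonyl of 9, and no strong base is needed.

Step 8
Reactants: 10 (4S)-4-benzyl-3-{[2,5-bis(benzyloxy)-3,4-dimethoxyphenyl]acetyl}-1,3-oxazolidin-2-one; 11 tert-butyl acrylate
Product: 13 tert-butyl (4S)-5-[(4S)-4-benzyl-2-oxo-1,3-oxazolidin-3-yl]-4-[2,5-bis(benzyloxy)-3,4-dimethoxyphenyl]-5-oxopentanoate, via chlorotitanium Z-enolate 12 (not isolated)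
Conditions: TiCl3(OiPr) (from TiCl4 and Ti(OiPr)4), iPr2NEt, CH2Cl2, 0 °C; then 11 (1.5 equiv), 0 °C; aq. NH4Cl
Reagents that add atoms: TiCl3(OiPr), CC(C)O[Ti](Cl)(Cl)Cl (its atoms stand in 12 only)
Why: Soft enolisation gives the chelated Z-enolate 12, which adds to the acrylate from the face opposite the benzyl group of the auxiliary (auxiliary-controlled Michael addition of a chlorotitanium imide enolate) and so sets the future C3 as S.

Step 9
Reactants: 13 tert-butyl (4S)-5-[(4S)-4-benzyl-2-oxo-1,3-oxazolidin-3-yl]-4-[2,5-bis(benzyloxy)-3,4-dimethoxyphenyl]-5-oxopentanoate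
Product: 14 tert-butyl (4S)-4-[2,5-bis(benzyloxy)-3,4-dimethoxyphenyl]-5-hydroxypentanoate
Conditions: LiBH4, THF, 0 °C
Reagents that add atoms: none
Why: LiBH4 reduces the activated exocyclic imide carbonyl to the primary alcohol and releases the auxiliary, while the tert-butyl ester is inert at 0 °C and the weakly basic medium should not epimerise the benzylic centre.

Step 10
Reactants: 14 tert-butyl (4S)-4-[2,5-bis(benzyloxy)-3,4-dimethoxyphenyl]-5-hydroxypentanoate
Product: 15 (5S)-5-[2,5-bis(benzyloxy)-3,4-dimethoxyphenyl]oxan-2-one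
Conditions: p-TsOH·H2O (10 mol %), toluene, 70 °C
Reagents that add atoms: none
Why: Acid-catalysed loss of isobutene from the tert-butyl ester and 6-exo-trig lactonisation of the δ-hydroxy acid give the δ-lactone without touching the stereocentre.

Step 11
Reactants: 15 (5S)-5-[2,5-bis(benzyloxy)-3,4-dimethoxyphenyl]oxan-2-one
Product: 16 (3E,5S)-5-[2,5-bis(benzyloxy)-3,4-dimethoxyphenyl]-3-[(dimethylamino)methylidene]oxan-2-one
Conditions: tBuOCH(NMe2)2 (3 equiv), toluene, 100 °C
Reagents that add atoms: tert-butoxybis(dimethylamino)methane, CC(C)(C)OC(N(C)C)N(C)C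
Why: Aminomethylenation at C4a, the only enolisable carbon, uses the aminal ester because it releases tert-butoxide and a formamidinium ion and is therefore more reactive toward a lactone than DMF dimethyl acetal, and it should give the thermodynamically preferred E vinylogous carbamate.

Step 12
Reactants: 16 (3E,5S)-5-[2,5-bis(benzyloxy)-3,4-dimethoxyphenyl]-3-[(dimethylamino)methylidene]oxan-2-one; 17 1,3-dimethoxyacetone
Product: 19 (2S)-2-[2,5-bis(benzyloxy)-3,4-dimethoxyphenyl]-3-(2,4-dihydroxy-3,5-dimethoxyphenyl)propan-1-ol, via oxobutylidene lactone 18 (not isolated)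
Conditions: 17 (3 equiv), KOtBu (5 equiv), THF-tBuOH, argon stream, 0 °C to rt, then 60 °C; degassed 1 M HCl
Reagents that add atoms: none
Why: The potassium enolate of 17 attacks the aminomethylene carbon C5 of 16 through C6 and dimethylamine leaves, which gives 18 as an extended dienolate in which the C4a-C5 bond has lost its double-bond character and can turn the ketone chain to the side of the lactone carbonyl. Proton exchange through tBuOH makes the C8 enolate available, it acylates on carbon at C8a in a 6-(enolendo)-exo-trig Claisen closure, the tetrahedral intermediate expels the lactone oxygen as the C2 alkoxide, and two enolisations turn the cyclohexenedione into the resorcinolate of ring A. The closest known reaction type is the base-mediated [3+3] Michael (addition-elimination)/Claisen synthesis of resorcinols from acetonedicarboxylates or dibenzyl ketones and alkoxymethylene esters or alkynoates, next to the consecutive Michael-Claisen reaction of acetone derivatives with acrylates to cyclohexane-1,3-diones. No stereocentre is formed, and C3 is kept because it bears no acidifying group and the C4 methylene separates it from every enolisable position. The selectivity needed is C- over O-acylation: closure through the C7 enolate oxygen would give a 2-pyranone, but this acyl transfer is reversible since the tethered C2 alkoxide or tert-butoxide reopens the pyranone, whereas C-acylation ends in the aromatic dianion, so excess base and heat should drain the equilibria towards 19. Regiochemistry is secured by the symmetry of 17, as either α-carbon and either order of the two bond formations lead to the same ring with OMe on C6 and C8 and free hydroxyls on C7 and C8a.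

Step 13
Reactants: 19 (2S)-2-[2,5-bis(benzyloxy)-3,4-dimethoxyphenyl]-3-(2,4-dihydroxy-3,5-dimethoxyphenyl)propan-1-ol
Product: 20 (3S)-3-[2,5-bis(benzyloxy)-3,4-dimethoxyphenyl]-6,8-dimethoxychroman-7-ol
Conditions: PPh3, DIAD, THF (0.01 M), 0 °C to rt, argon
Reagents that add atoms: none
Why: In this Mitsunobu etherification the C8a phenoxide displaces the phosphonium-activated C2 oxygen in a 6-exo-tet closure, the C7 hydroxyl cannot reach C2, and C3 keeps its configuration because it takes no part.

Step 14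
Reactants: 20 (3S)-3-[2,5-bis(benzyloxy)-3,4-dimethoxyphenyl]-6,8-dimethoxychroman-7-ol
Product: 21 5-[(3S)-7-hydroxy-6,8-dimethoxychroman-3-yl]-2,3-dimethoxybenzene-1,4-diol
Conditions: H2 (1 atm), Pd/C, EtOAc-MeOH, rt; filtered under argon and used at once
Reagents that add atoms: none
Why: Hydrogenolysis over Pd/C cleaves the two benzylic C-O bonds of the aryl benzyl ethers, while the O1-C2 bond of the chroman is not benzylic and stays.

Step 15
Reactants: 21 5-[(3S)-7-hydroxy-6,8-dimethoxychroman-3-yl]-2,3-dimethoxybenzene-1,4-diol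
Product: 22 5-[(3S)-7-hydroxy-6,8-dimethoxychroman-3-yl]-2,3-dimethoxycyclohexa-2,5-diene-1,4-dione
Conditions: Ag2O (1.1 equiv), Na2SO4, Et2O-CH2Cl2, rt, short contact
Reagents that add atoms: none
Why: Ag2O oxidises the tetraoxygenated hydroquinone to the quinone at a much lower potential than the isolated C7 phenol, so close to one equivalent of oxidant should leave ring A intact.

**Compound list**
1 | 2,3-dimethoxyphenol | COc1cccc(O)c1OC | starting material
2 | 2,3-dimethoxy-1,4-benzoquinone | COC1=C(OC)C(=O)C=CC1=O | intermediate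
3 | 2,3-dimethoxybenzene-1,4-diol | COc1c(O)ccc(O)c1OC | intermediate
4 | 1,4-bis(benzyloxy)-2,3-dimethoxybenzene | COc1c(OCc2ccccc2)ccc(OCc2ccccc2)c1OC | intermediate
5 | 1,4-bis(benzyloxy)-5-bromo-2,3-dimethoxybenzene | COc1c(OC)c(OCc2ccccc2)c(Br)cc1OCc1ccccc1 | intermediate
6 | tert-butyl [2,5-bis(benzyloxy)-3,4-dimethoxyphenyl]acetate | COc1c(OC)c(OCc2ccccc2)c(CC(=O)OC(C)(C)C)cc1OCc1ccccc1 | intermediate
7 | [2,5-bis(benzyloxy)-3,4-dimethoxyphenyl]acetic acid | COc1c(OC)c(OCc2ccccc2)c(CC(=O)O)cc1OCc1ccccc1 | intermediate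
8 | (4S)-4-benzyl-1,3-oxazolidin-2-one | O=C1N[C@@H](Cc2ccccc2)CO1 | starting material
9 | [2,5-bis(benzyloxy)-3,4-dimethoxyphenyl]acetic pivalic anhydride (not isolated) | COc1c(OC)c(OCc2ccccc2)c(CC(=O)OC(=O)C(C)(C)C)cc1OCc1ccccc1 | intermediate
10 | (4S)-4-benzyl-3-{[2,5-bis(benzyloxy)-3,4-dimethoxyphenyl]acetyl}-1,3-oxazolidin-2-one | COc1c(OC)c(OCc2ccccc2)c(CC(=O)N2[C@@H](Cc3ccccc3)COC2=O)cc1OCc1ccccc1 | intermediate
11 | tert-butyl acrylate | C=CC(=O)OC(C)(C)C | starting material
12 | dichloro(isopropoxy)titanium Z-enolate of 10 (not isolated) | COc1c(OC)c(OCc2ccccc2)c(/C=C(\O[Ti](Cl)(Cl)OC(C)C)N2[C@@H](Cc3ccccc3)COC2=O)cc1OCc1ccccc1 | intermediate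
13 | tert-butyl (4S)-5-[(4S)-4-benzyl-2-oxo-1,3-oxazolidin-3-yl]-4-[2,5-bis(benzyloxy)-3,4-dimethoxyphenyl]-5-oxopentanoate | CC(C)(C)OC(=O)CC[C@@H](c1cc(OCc2ccccc2)c(OC)c(OC)c1OCc1ccccc1)C(=O)N1[C@@H](Cc2ccccc2)COC1=O | intermediate
14 | tert-butyl (4S)-4-[2,5-bis(benzyloxy)-3,4-dimethoxyphenyl]-5-hydroxypentanoate | CC(C)(C)OC(=O)CC[C@@H](c1cc(OCc2ccccc2)c(OC)c(OC)c1OCc1ccccc1)CO | intermediate
15 | (5S)-5-[2,5-bis(benzyloxy)-3,4-dimethoxyphenyl]oxan-2-one | O=C1CC[C@@H](c2cc(OCc3ccccc3)c(OC)c(OC)c2OCc2ccccc2)CO1 | intermediate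
16 | (3E,5S)-5-[2,5-bis(benzyloxy)-3,4-dimethoxyphenyl]-3-[(dimethylamino)methylidene]oxan-2-one | CN(C)/C=C1\C[C@@H](c2cc(OCc3ccccc3)c(OC)c(OC)c2OCc2ccccc2)COC1=O | intermediate
17 | 1,3-dimethoxyacetone | COCC(=O)COC | starting material
18 | (5S)-5-[2,5-bis(benzyloxy)-3,4-dimethoxyphenyl]-3-(2,4-dimethoxy-3-oxobutylidene)oxan-2-one, present as its potassium dienolate, alkene geometry and C6 centre not fixed (not isolated) | COCC(=O)C(OC)C=C1C[C@@H](c2cc(OCc3ccccc3)c(OC)c(OC)c2OCc2ccccc2)COC1=O | intermediate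
19 | (2S)-2-[2,5-bis(benzyloxy)-3,4-dimethoxyphenyl]-3-(2,4-dihydroxy-3,5-dimethoxyphenyl)propan-1-ol | COc1c(OC)c(OCc2ccccc2)c([C@@H](CO)Cc2cc(OC)c(O)c(OC)c2O)cc1OCc1ccccc1 | intermediate
20 | (3S)-3-[2,5-bis(benzyloxy)-3,4-dimethoxyphenyl]-6,8-dimethoxychroman-7-ol | COc1c(OC)c(OCc2ccccc2)c([C@H]2COc3c(cc(OC)c(O)c3OC)C2)cc1OCc1ccccc1 | intermediate
21 | 5-[(3S)-7-hydroxy-6,8-dimethoxychroman-3-yl]-2,3-dimethoxybenzene-1,4-diol | COc1c(OC)c(O)c([C@H]2COc3c(cc(OC)c(O)c3OC)C2)cc1O | intermediate
22 | 5-[(3S)-7-hydroxy-6,8-dimethoxychroman-3-yl]-2,3-dimethoxycyclohexa-2,5-diene-1,4-dione (CNP0121136.1) | COC1=C(OC)C(=O)C([C@H]2COc3c(cc(OC)c(O)c3OC)C2)=CC1=O | target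

**Total step count:** 15. **Longest linear sequence:** 15 steps (1 to 22); 8, 11 and 17 are bought.

**Steps most likely to fail**

1. **Step 12.**
   - Both partners are less activated than the usual partners of this annulation.
   - The vinylogous carbamate may take up the ketone enolate so slowly that self-aldol condensation uses up 17.
   - After the first bond, closure through the C7 enolate oxygen may hold the material at the pyranone stage.
   - The electron-rich resorcinolate may be oxidised by traces of air.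
   - The fallback sets out from 10 and returns at 21, with ring A brought in preformed.
     - Syringaldehyde is brominated (Br2, AcOH) to 2-bromo-4-hydroxy-3,5-dimethoxybenzaldehyde F1.
     - It is benzylated (BnBr, K2CO3, DMF) to 4-(benzyloxy)-2-bromo-3,5-dimethoxybenzaldehyde F2.
     - NaBH4 in MeOH reduces this to [4-(benzyloxy)-2-bromo-3,5-dimethoxyphenyl]methanol F3.
     - PBr3 (CH2Cl2, 0 °C) turns it into 2-(benzyloxy)-4-bromo-5-(bromomethyl)-1,3-dimethoxybenzene F4.
     - The sodium enolate of 10 (NaN(SiMe3)2, THF, -78 °C) is alkylated with F4 from the face opposite the auxiliary benzyl group to (4S)-4-benzyl-3-{(2S)-3-[4-(benzyloxy)-2-bromo-3,5-dimethoxyphenyl]-2-[2,5-bis(benzyloxy)-3,4-dimethoxyphenyl]propanoyl}-1,3-oxazolidin-2-one F5.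
     - LiBH4 gives (2S)-3-[4-(benzyloxy)-2-bromo-3,5-dimethoxyphenyl]-2-[2,5-bis(benzyloxy)-3,4-dimethoxyphenyl]propan-1-ol F6.
     - An intramolecular Ullmann-type C-O coupling (CuI, 1,10-phenanthroline, Cs2CO3, toluene, 110 °C) closes ring C to (3S)-7-(benzyloxy)-3-[2,5-bis(benzyloxy)-3,4-dimethoxyphenyl]-6,8-dimethoxychroman F7.
     - Hydrogenolysis of the three benzyl ethers (H2, Pd/C) gives 21.

2. **Step 8.**
   - The Lewis acid may strip the ortho benzyl ether.
   - The hindered enolate may add so slowly that the acrylate oligomerises.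
   - Facial selectivity may be eroded, or the acidic benzylic centre may epimerise on work-up.
   - The fallback sets out from 10 and returns at 15 without a Lewis acid.
     - Alkylation of the sodium enolate (NaN(SiMe3)2, allyl iodide, THF, -78 °C) gives (4S)-4-benzyl-3-{(2S)-2-[2,5-bis(benzyloxy)-3,4-dimethoxyphenyl]pent-4-enoyl}-1,3-oxazolidin-2-one F8.
     - LiBH4 gives (2S)-2-[2,5-bis(benzyloxy)-3,4-dimethoxyphenyl]pent-4-en-1-ol F9.
     - Hydroboration-oxidation (9-BBN, then H2O2, NaOH) gives (2S)-2-[2,5-bis(benzyloxy)-3,4-dimethoxyphenyl]pentane-1,5-diol F10.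
     - TEMPO with PhI(OAc)2 oxidises the unhindered C5 alcohol first, so that lactol formation and further oxidation lead to 15.

3. **Step 13.**
   - Intermolecular alkylation at the C7 phenol may lead to oligomers.
   - The azodicarboxylate may oxidise the electron-rich ring.
   - The fallback sets out from 19 and returns at 20, and separates activation from ring closure.
     - An Appel reaction (CBr4, PPh3, CH2Cl2, 0 °C), which leaves phenols alone, gives 4-{(2S)-2-[2,5-bis(benzyloxy)-3,4-dimethoxyphenyl]-3-bromopropyl}-2,6-dimethoxybenzene-1,3-diol F11.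
     - An intramolecular Williamson closure (K2CO3, acetone, reflux, argon, high dilution) through the C8a phenoxide gives 20.

**Further compounds**
F1 | step 12 | 2-bromo-4-hydroxy-3,5-dimethoxybenzaldehyde | COc1cc(C=O)c(Br)c(OC)c1O
F2 | step 12 | 4-(benzyloxy)-2-bromo-3,5-dimethoxybenzaldehyde | COc1cc(C=O)c(Br)c(OC)c1OCc1ccccc1
F3 | step 12 | [4-(benzyloxy)-2-bromo-3,5-dimethoxyphenyl]methanol | COc1cc(CO)c(Br)c(OC)c1OCc1ccccc1
F4 | step 12 | 2-(benzyloxy)-4-bromo-5-(bromomethyl)-1,3-dimethoxybenzene | COc1cc(CBr)c(Br)c(OC)c1OCc1ccccc1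
F5 | step 12 | (4S)-4-benzyl-3-{(2S)-3-[4-(benzyloxy)-2-bromo-3,5-dimethoxyphenyl]-2-[2,5-bis(benzyloxy)-3,4-dimethoxyphenyl]propanoyl}-1,3-oxazolidin-2-one | COc1cc(C[C@@H](c2cc(OCc3ccccc3)c(OC)c(OC)c2OCc2ccccc2)C(=O)N2[C@@H](Cc3ccccc3)COC2=O)c(Br)c(OC)c1OCc1ccccc1
F6 | step 12 | (2S)-3-[4-(benzyloxy)-2-bromo-3,5-dimethoxyphenyl]-2-[2,5-bis(benzyloxy)-3,4-dimethoxyphenyl]propan-1-ol | COc1cc(C[C@@H](c2cc(OCc3ccccc3)c(OC)c(OC)c2OCc2ccccc2)CO)c(Br)c(OC)c1OCc1ccccc1
F7 | step 12 | (3S)-7-(benzyloxy)-3-[2,5-bis(benzyloxy)-3,4-dimethoxyphenyl]-6,8-dimethoxychroman | COc1c(OC)c(OCc2ccccc2)c([C@H]2COc3c(cc(OC)c(OCc4ccccc4)c3OC)C2)cc1OCc1ccccc1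
F8 | step 8 | (4S)-4-benzyl-3-{(2S)-2-[2,5-bis(benzyloxy)-3,4-dimethoxyphenyl]pent-4-enoyl}-1,3-oxazolidin-2-one | C=CC[C@@H](c1cc(OCc2ccccc2)c(OC)c(OC)c1OCc1ccccc1)C(=O)N1[C@@H](Cc2ccccc2)COC1=O
F9 | step 8 | (2S)-2-[2,5-bis(benzyloxy)-3,4-dimethoxyphenyl]pent-4-en-1-ol | C=CC[C@@H](c1cc(OCc2ccccc2)c(OC)c(OC)c1OCc1ccccc1)CO
F10 | step 8 | (2S)-2-[2,5-bis(benzyloxy)-3,4-dimethoxyphenyl]pentane-1,5-diol | OCCC[C@@H](c1cc(OCc2ccccc2)c(OC)c(OC)c1OCc1ccccc1)CO
F11 | step 13 | 4-{(2S)-2-[2,5-bis(benzyloxy)-3,4-dimethoxyphenyl]-3-bromopropyl}-2,6-dimethoxybenzene-1,3-diol | COc1c(OC)c(OCc2ccccc2)c([C@@H](CBr)Cc2cc(OC)c(O)c(OC)c2O)cc1OCc1ccccc1
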